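## Retrosynthetic overview
1. The last steps are acid removal of the acetonide and tert-butyl ester and, before that, a Mitsunobu ester bond at C16–O between alcohol 19 and ferulic acid 23. Ferulic acid comes from catechol by O-methylation, iodination and a Heck reaction.
2. C13–C14 is made by nickel hydride hydroalkylation of the C12=C13 vinyl group with (S)-3-bromo-2-methylpropan-1-ol, which brings C15. The C6 carboxyl comes from directed lithiation.
3. C4–C11 and both of these centres come from an iridium-catalysed branched crotylation of β-tetralone 10 (new). The C3 ketone is then deleted.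
4. The key step makes ring B by one-carbon ring expansion of indanone 8. The aryl carbon C4a shifts 1,2 onto a diazo carbon, so C4 is inserted between C3 and C4a.
5. Ring order: arene (catechol), then the five-membered ring (cuprate opening of (S)-β-butyrolactone sets C1, then Friedel–Crafts closure), then the six-membered ring B by expansion.

Assumption: atom labels follow serrulatane numbering (C1 ring CH–CH3, C4 ring CH with the side chain, C6 carboxyl position, C7/C8 oxygens, C11 and C15 side-chain CH–CH3, C16 CH2O), and the ligand antipode in step 5 is assigned by analogy with the accepted facial model, its mirror image being equally available.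

## Route

Step 1
Reactants: 1 catechol
Product: 2 2,2-dimethyl-1,3-benzodioxole
Conditions: 2,2-dimethoxypropane, TsOH (cat.), toluene, reflux, MeOH removed over 4 Å MS
Reagents that add atoms: 2,2-dimethoxypropane, COC(C)(C)OC
Why: Acid-catalysed transketalisation driven by methanol removal masks both phenols with one base-stable, TFA-labile group whose oxygens also direct lithiation.

Step 2
Reactants: 2 2,2-dimethyl-1,3-benzodioxole; 3 (S)-β-butyrolactone
Product: 6 (3R)-3-(2,2-dimethyl-1,3-benzodioxol-4-yl)butanoic acid, via aryllithium 4 (not isolated), via lithium diarylcuprate 5 (not isolated)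
Conditions: n-BuLi, TMEDA, Et2O, 0 °C to rt; CuBr·SMe2 (0.5 equiv), THF, −40 °C; 3 (0.45 equiv), −40 to 0 °C; 1 M HCl
Reagents that add atoms: none
Why: Directed ortho-metalation next to the ring oxygen is followed by Gilman cuprate SN2 opening of the β-lactone at the alkyl C–O carbon with inversion, so the (S)-lactone gives (R)-C1 and the free acid in one operation.

Step 3
Reactants: 6 (3R)-3-(2,2-dimethyl-1,3-benzodioxol-4-yl)butanoic acid
Product: 8 (3R)-3-methyl-4,5-(isopropylidenedioxy)indan-1-one, via acid chloride 7 (not isolated)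
Conditions: (COCl)2, DMF (cat.), CH2Cl2, 0 °C to rt; SnCl4, CH2Cl2, −20 to 0 °C
Reagents that add atoms: none
Why: Intramolecular Friedel–Crafts acylation can close only at the free ortho carbon C4a, which is para to O7 and therefore activated, and the anhydrous conditions spare the aryl ketal and C1.

Step 4
Reactants: 8 (3R)-3-methyl-4,5-(isopropylidenedioxy)indan-1-one
Product: 10 (4R)-4-methyl-5,6-(isopropylidenedioxy)-3,4-dihydronaphthalen-2(1H)-one, via alpha-silyl ketone 9 (not isolated)
Conditions: TMSCHN2, BF3·OEt2, CH2Cl2, −78 to −20 °C; then 1 M HCl, THF, rt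
Reagents that add atoms: trimethylsilyldiazomethane, C[Si](C)(C)C=[N+]=[N-]
Why: In this Büchner–Curtius–Schlotterbeck (Tiffeneau–Demjanov-type) homologation the diazo carbon adds to the BF3-activated ketone and the electron-rich para-oxygenated aryl carbon C4a shifts 1,2 to it as N2 leaves, which expands the five-membered ring to ring B, while the bulky α-silyl ketone resists a second insertion until it is protodesilylated.

Step 5
Reactants: 10 (4R)-4-methyl-5,6-(isopropylidenedioxy)-3,4-dihydronaphthalen-2(1H)-one; 11 (E)-crotyl chloride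
Product: 13 (1S,4R)-1-[(2S)-but-3-en-2-yl]-4-methyl-5,6-(isopropylidenedioxy)-3,4-dihydronaphthalen-2(1H)-one (serrulatane centres 1R 4S 11S), via lithium enolate 12 (not isolated)
Conditions: [Ir(cod)Cl]2 (2 mol %), (Ra,R,R)-BINOL N,N-bis(1-phenylethyl)phosphoramidite (4 mol %), TBD (10 mol %), LiOt-Bu (1.05 equiv), degassed THF, 0 to 25 °C; then DBU (0.2 equiv), 25 °C
Reagents that add atoms: none
Why: Proposed new method: the conjugated C3–C4 lithium enolate of a β-tetralone (a soft benzylic enolate that forms regioselectively toward C4) is used for the first time as nucleophile for a cyclometalated iridium phosphoramidite π-crotyl complex; ionisation of 11 gives the π-allyl species and outer-sphere attack anti to the metal occurs at the methyl-bearing terminus (branched product) on the allyl face fixed by the ligand, which sets C11 as S, while the enolate reacts on the face opposite the C1 methyl group (held pseudoaxial by the peri oxygen on C8), which sets C4 as S, and because C4 stays epimerisable the DBU treatment converts any cis epimer into the favoured trans-1,4 ketone; closest known reaction type: iridium-catalysed asymmetric allylic alkylation of cyclic β-keto esters with crotyl chloride and of α-tetralone enolates.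

Step 6
Reactants: 13 (1S,4R)-1-[(2S)-but-3-en-2-yl]-4-methyl-5,6-(isopropylidenedioxy)-3,4-dihydronaphthalen-2(1H)-one
Product: 15 (1S,4R)-1-[(2S)-but-3-en-2-yl]-4-methyl-5,6-(isopropylidenedioxy)-1,2,3,4-tetrahydronaphthalene, via tosylhydrazone 14 (not isolated)
Conditions: TsNHNH2, EtOH, 60 °C; evaporate; catecholborane, CHCl3, −10 °C; NaOAc·3H2O, 60 °C
Reagents that add atoms: none
Why: In this Caglioti-type tosylhydrazone reduction hydride adds to C=N, sulfinate leaves and the diazene loses N2 under mild conditions that leave the terminal alkene, the ketal and the already thermodynamic C4 centre untouched.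

Step 7
Reactants: 15 (1S,4R)-1-[(2S)-but-3-en-2-yl]-4-methyl-5,6-(isopropylidenedioxy)-1,2,3,4-tetrahydronaphthalene
Product: 17 tert-butyl (5R,8S)-8-[(2S)-but-3-en-2-yl]-5-methyl-3,4-(isopropylidenedioxy)-5,6,7,8-tetrahydronaphthalene-2-carboxylate, via C6 aryllithium 16 (not isolated)
Conditions: s-BuLi, TMEDA, THF, −78 °C; Boc2O, −78 °C to rt
Reagents that add atoms: di-tert-butyl dicarbonate, CC(C)(C)OC(=O)OC(=O)OC(C)(C)C
Why: In this directed ortho-metalation O7 guides the base to C6, the only free position ortho to oxygen, and acylation of the aryllithium by Boc2O gives the hindered tert-butyl ester directly.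

Step 8
Reactants: 17 tert-butyl (5R,8S)-8-[(2S)-but-3-en-2-yl]-5-methyl-3,4-(isopropylidenedioxy)-5,6,7,8-tetrahydronaphthalene-2-carboxylate; 18 (S)-3-bromo-2-methylpropan-1-ol
Product: 19 tert-butyl (5R,8S)-8-[(2S,6R)-7-hydroxy-6-methylheptan-2-yl]-5-methyl-3,4-(isopropylidenedioxy)-5,6,7,8-tetrahydronaphthalene-2-carboxylate
Conditions: NiBr2·diglyme (10 mol %), 4,4'-di-tert-butyl-2,2'-bipyridine (12 mol %), (EtO)2MeSiH, Na2CO3, 18 (2 equiv), DMA, 25 °C
Reagents that add atoms: none
Why: In this nickel hydride catalysed anti-Markovnikov reductive hydroalkylation Ni–H adds to the terminal alkene to give the primary C13 alkylnickel, which captures the primary C14 radical from 18 and reductively eliminates, the free OH is tolerated, and C15 comes unchanged from the chiral pool (its descriptor changes from S to R only because the CIP priorities change).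

Step 9
Reactants: 1 catechol
Product: 20 2-methoxyphenol (guaiacol)
Conditions: MeI (1.0 equiv), K2CO3 (1.0 equiv), acetone, reflux
Reagents that add atoms: iodomethane, CI
Why: Williamson mono-O-methylation with limiting MeI alkylates the monoanion once, and guaiacol is easily separated from catechol and the dimethyl ether.

Step 10
Reactants: 20 2-methoxyphenol
Product: 21 4-iodo-2-methoxyphenol
Conditions: N-iodosuccinimide, TsOH (cat.), MeCN, rt
Reagents that add atoms: N-iodosuccinimide, O=C1CCC(=O)N1I
Why: Electrophilic aromatic iodination goes para to the free OH, the stronger donor.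

Step 11
Reactants: 21 4-iodo-2-methoxyphenol; 22 acrylic acid
Product: 23 (E)-ferulic acid
Conditions: Pd(OAc)2 (2 mol %), P(o-tol)3 (4 mol %), Et3N, DMF, 90 °C
Reagents that add atoms: none
Why: In this Mizoroki–Heck reaction syn insertion and syn β-hydride elimination give the E alkene, and the free phenol and acid are tolerated as their ammonium salts.

Step 12
Reactants: 19 tert-butyl (5R,8S)-8-[(2S,6R)-7-hydroxy-6-methylheptan-2-yl]-5-methyl-3,4-(isopropylidenedioxy)-5,6,7,8-tetrahydronaphthalene-2-carboxylate; 23 (E)-ferulic acid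
Product: 24 tert-butyl (5R,8S)-8-[(2S,6R)-7-{[(E)-3-(4-hydroxy-3-methoxyphenyl)prop-2-enoyl]oxy}-6-methylheptan-2-yl]-5-methyl-3,4-(isopropylidenedioxy)-5,6,7,8-tetrahydronaphthalene-2-carboxylate
Conditions: PPh3, DIAD, THF, 0 °C to rt
Reagents that add atoms: none
Why: In this Mitsunobu esterification only the carboxylic acid is acidic enough to protonate the betaine and act as nucleophile, so the free phenol is left alone, and the reacting carbon C16 is not stereogenic.

Step 13
Reactants: 24 protected feruloyl ester
Product: 25 CNP0535851.1, (5R,8S)-3,4-dihydroxy-8-[(2S,6R)-7-{[(E)-3-(4-hydroxy-3-methoxyphenyl)prop-2-enoyl]oxy}-6-methylheptan-2-yl]-5-methyl-5,6,7,8-tetrahydronaphthalene-2-carboxylic acid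
Conditions: TFA–H2O (9:1), CH2Cl2, 0 °C to rt
Reagents that add atoms: none
Why: Acidolysis removes the tert-butyl ester by loss of isobutene and hydrolyses the aryl ketal in the same pot, while the primary alkyl ferulate, the aryl methyl ether and all four stereocentres are inert to TFA.

## Compound list
1 | catechol | Oc1ccccc1O | starting material
2 | 2,2-dimethyl-1,3-benzodioxole | CC1(C)Oc2ccccc2O1 | intermediate
3 | (S)-β-butyrolactone, (4S)-4-methyloxetan-2-one | C[C@H]1CC(=O)O1 | starting material
4 | 2,2-dimethyl-1,3-benzodioxol-4-yllithium | [Li]c1cccc2OC(C)(C)Oc12 | intermediate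
5 | lithium bis(2,2-dimethyl-1,3-benzodioxol-4-yl)cuprate | [Li+].CC1(C)Oc2cccc([Cu-]c3cccc4OC(C)(C)Oc34)c2O1 | intermediate
6 | (3R)-3-(2,2-dimethyl-1,3-benzodioxol-4-yl)butanoic acid | C[C@H](CC(=O)O)c1cccc2OC(C)(C)Oc12 | intermediate
7 | (3R)-3-(2,2-dimethyl-1,3-benzodioxol-4-yl)butanoyl chloride | C[C@H](CC(=O)Cl)c1cccc2OC(C)(C)Oc12 | intermediate
8 | (3R)-3-methyl-4,5-(isopropylidenedioxy)indan-1-one | C[C@@H]1CC(=O)c2ccc3OC(C)(C)Oc3c12 | intermediate
9 | (4R)-4-methyl-1-(trimethylsilyl)-5,6-(isopropylidenedioxy)-3,4-dihydronaphthalen-2(1H)-one | C[C@@H]1CC(=O)C([Si](C)(C)C)c2ccc3OC(C)(C)Oc3c12 | intermediate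
10 | (4R)-4-methyl-5,6-(isopropylidenedioxy)-3,4-dihydronaphthalen-2(1H)-one | C[C@@H]1CC(=O)Cc2ccc3OC(C)(C)Oc3c12 | intermediate
11 | (E)-crotyl chloride, (E)-1-chlorobut-2-ene | C/C=C/CCl | starting material
12 | lithium C3–C4 enolate of 10 | C[C@@H]1CC([O-])=Cc2ccc3OC(C)(C)Oc3c12.[Li+] | intermediate
13 | (1S,4R)-1-[(2S)-but-3-en-2-yl]-4-methyl-5,6-(isopropylidenedioxy)-3,4-dihydronaphthalen-2(1H)-one | C=C[C@H](C)[C@@H]2C(=O)C[C@@H](C)c3c2ccc4OC(C)(C)Oc34 | intermediate
14 | N-tosylhydrazone of 13 | C=C[C@H](C)[C@@H]2C(=NNS(=O)(=O)c5ccc(C)cc5)C[C@@H](C)c3c2ccc4OC(C)(C)Oc34 | intermediate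
15 | (1S,4R)-1-[(2S)-but-3-en-2-yl]-4-methyl-5,6-(isopropylidenedioxy)-1,2,3,4-tetrahydronaphthalene | C=C[C@H](C)[C@@H]2CC[C@@H](C)c3c2ccc4OC(C)(C)Oc34 | intermediate
16 | C6-lithio derivative of 15 | C=C[C@H](C)[C@@H]2CC[C@@H](C)c3c2cc([Li])c4OC(C)(C)Oc34 | intermediate
17 | tert-butyl (5R,8S)-8-[(2S)-but-3-en-2-yl]-5-methyl-3,4-(isopropylidenedioxy)-5,6,7,8-tetrahydronaphthalene-2-carboxylate | C=C[C@H](C)[C@@H]2CC[C@@H](C)c3c2cc(C(=O)OC(C)(C)C)c4OC(C)(C)Oc34 | intermediate
18 | (S)-3-bromo-2-methylpropan-1-ol | OC[C@H](C)CBr | starting material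
19 | tert-butyl (5R,8S)-8-[(2S,6R)-7-hydroxy-6-methylheptan-2-yl]-5-methyl-3,4-(isopropylidenedioxy)-5,6,7,8-tetrahydronaphthalene-2-carboxylate | OC[C@H](C)CCC[C@H](C)[C@@H]2CC[C@@H](C)c3c2cc(C(=O)OC(C)(C)C)c4OC(C)(C)Oc34 | intermediate
20 | 2-methoxyphenol (guaiacol) | COc1ccccc1O | intermediate
21 | 4-iodo-2-methoxyphenol | COc1cc(I)ccc1O | intermediate
22 | acrylic acid | C=CC(=O)O | starting material
23 | (E)-ferulic acid | COc1cc(/C=C/C(=O)O)ccc1O | intermediate
24 | acetonide tert-butyl ester of the target | COc1cc(/C=C/C(=O)OC[C@H](C)CCC[C@H](C)[C@@H]2CC[C@@H](C)c3c2cc(C(=O)OC(C)(C)C)c4OC(C)(C)Oc34)ccc1O | intermediate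
25 | CNP0535851.1 (1R,4S,11S,15R) | COc1cc(/C=C/C(=O)OC[C@H](C)CCC[C@H](C)[C@@H]2CC[C@@H](C)c3c2cc(C(=O)O)c(O)c3O)ccc1O | target

## Step count and risks
Total step count: 13. The longest linear sequence is 10 steps (steps 1 to 8, then 12 and 13).

**Step 5 (the proposed new step).**
- Possible failures are uncatalysed linear SN2 crotylation of the enolate, O-allylation, and poor control at C4.
- The fallback sets out from 10 and comes back at 13, and it uses a known aliphatic Claisen rearrangement in place of metal catalysis.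
- Ketone 10 is condensed with (E)-but-2-en-1-ol (cat. TsOH, toluene, Dean–Stark) to give the conjugated crotyl enol ether (4R)-2-[(E)-but-2-enyloxy]-4-methyl-5,6-(isopropylidenedioxy)-3,4-dihydronaphthalene F2, which is heated at about 170 °C in xylene.
- The chair transition state of the E-crotyl ether places the aryl carbon and the C11 methyl group syn along C3–C4–C11–C12.
- Bond formation anti to the C1 methyl group then gives the 1R,4S,11S ketone 13, and DBU corrects C4 if needed.

**Step 4 (ring expansion).**
- The para-oxygenated aryl ketone may add the diazo reagent slowly, or it may give epoxide or the alkyl-shift isomer.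
- The fallback sets out from 8 and comes back at 10, and it keeps the aryl 1,2-shift but triggers it oxidatively.
- Wittig methylenation (MePPh3Br, KOt-Bu, THF) gives (3R)-3-methyl-1-methylidene-4,5-(isopropylidenedioxy)indane F1.
- Treatment of F1 with the trivalent iodine reagent PhI(OH)OTs in 95 % MeOH at rt adds iodine to the CH2 terminus. The aryl carbon then migrates as iodobenzene leaves, which gives β-tetralone 10.

**Step 8 (hydroalkylation).**
- Ni–H chain walking could erode C11, and the β-branched bromide could couple poorly.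
- The fallback sets out from 17 and comes back at 19.
- Cross metathesis of 17 with excess (R)-2-methylpent-4-en-1-ol (OC[C@H](C)CC=C; second-generation Hoveyda–Grubbs catalyst, CH2Cl2, 40 °C) gives tert-butyl (5R,8S)-8-[(2S,3E,6R)-7-hydroxy-6-methylhept-3-en-2-yl]-5-methyl-3,4-(isopropylidenedioxy)-5,6,7,8-tetrahydronaphthalene-2-carboxylate F3.
- Hydrogenation of F3 (H2, Pd/C, EtOAc) gives 19.

## Further compounds
F1 | step 4 | (3R)-3-methyl-1-methylidene-4,5-(isopropylidenedioxy)indane | C[C@@H]1CC(=C)c2ccc3OC(C)(C)Oc3c12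
F2 | step 5 | (4R)-2-[(E)-but-2-enyloxy]-4-methyl-5,6-(isopropylidenedioxy)-3,4-dihydronaphthalene | C[C@@H]1CC(OC/C=C/C)=Cc2ccc3OC(C)(C)Oc3c12
F3 | step 8 | tert-butyl (5R,8S)-8-[(2S,3E,6R)-7-hydroxy-6-methylhept-3-en-2-yl]-5-methyl-3,4-(isopropylidenedioxy)-5,6,7,8-tetrahydronaphthalene-2-carboxylate | OC[C@H](C)C/C=C/[C@H](C)[C@@H]2CC[C@@H](C)c3c2cc(C(=O)OC(C)(C)C)c4OC(C)(C)Oc34
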